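**Retrosynthetic overview**
1. Feature: the six ring carbons (the two C–OH carbons in a 1,3-relation), the benzylic CH2 and the side-chain C=O carbon are eight consecutive atoms, C2–C9, of one alternating carbonyl–methylene chain. This chain is a palmitoyl-primed pentaketide whose C1 carboxyl carbon is absent from the target.
2. The target comes from its dioxolane (hydrolysis, last step), and that from methyl 2,4-dihydroxy-6-[(2-pentadecyl-1,3-dioxolan-2-yl)methyl]benzoate by saponification and decarboxylation in base.
3. The only ring, the benzene ring, is closed by C2–C7 aldol addition and aromatisation of methyl 9,9-(ethylenedioxy)-3,5,7-trioxotetracosanoate.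
4. The open chain is cut at C6–C7 into the trianion of methyl 3,5-dioxohexanoate and the 3-ketal of 3-oxooctadecanoic acid as its N-methoxy-N-methylamide. The amide is preferred to an ester because its α-protons are less acidic (less E1cB opening of the dioxolane) and its chelated adduct releases no acidic product before the quench.
5. The amide is built from palmitoyl chloride, Meldrum's acid, MeNHOMe and ethylene glycol in three steps. The diketo ester is built from the methyl acetoacetate dianion in one step.

Key step: step 6

Assumption: all β-dicarbonyl and polycarbonyl compounds are drawn in one tautomeric form although they exist as keto–enol mixtures. The target has no stereocentre, so no stereocontrol is required.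

Step 1
Reactants: 1 palmitoyl chloride; 2 Meldrum's acid
Product: 3 5-(1-hydroxyhexadecylidene)-2,2-dimethyl-1,3-dioxane-4,6-dione
Conditions: pyridine (2.2 equiv), CH2Cl2, 0 °C → rt; dilute aq HCl wash
Reagents that add atoms: none
Why: This is C-acylation of Meldrum's acid, in which the pyridine-generated enolate of the very acidic methylene attacks the acid chloride and the product rests as its hydrogen-bonded enol, which prevents a second acylation.

Step 2
Reactants: 3 5-(1-hydroxyhexadecylidene)-2,2-dimethyl-1,3-dioxane-4,6-dione
Product: 5 N-methoxy-N-methyl-3-oxooctadecanamide, via palmitoylketene 4 (not isolated)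
Conditions: MeNHOMe·HCl (1.2 equiv), Et3N (1.2 equiv), toluene, 90 °C
Reagents that add atoms: N,O-dimethylhydroxylamine hydrochloride, CNOC.Cl
Why: Thermal cycloreversion of the acyl Meldrum's acid expels acetone and CO2 to give the acylketene, which the weakly basic but nucleophilic hydroxylamine should trap (acylketene aminolysis) to give the β-keto Weinreb amide directly.

Step 3
Reactants: 5 N-methoxy-N-methyl-3-oxooctadecanamide; 6 ethylene glycol
Product: 7 N-methoxy-N-methyl-2-(2-pentadecyl-1,3-dioxolan-2-yl)acetamide
Conditions: pTsOH·H2O (cat.), toluene, reflux, Dean–Stark trap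
Reagents that add atoms: none
Why: This is acid-catalysed ketalisation driven by azeotropic removal of water, in which only the ketone carbonyl reacts and the tertiary amide, unlike an ester, cannot exchange with the diol.

Step 4
Reactants: 8 methyl acetoacetate; 9 N-methoxy-N-methylacetamide
Product: 11 methyl 3,5-dioxohexanoate, via dilithio dianion 10 (not isolated)
Conditions: LiN(iPr)2 (2.1 equiv), THF, 0 °C; then 9, −78 → 0 °C; aq HCl
Reagents that add atoms: none
Why: This is γ-acylation of a β-keto ester dianion, in which the more basic terminal carbanion attacks the Weinreb amide and the chelated tetrahedral adduct lasts until the quench, so neither over-addition nor proton exchange with the product interferes.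

Step 5
Reactants: 11 methyl 3,5-dioxohexanoate; 7 N-methoxy-N-methyl-2-(2-pentadecyl-1,3-dioxolan-2-yl)acetamide
Product: 13 methyl 9,9-(ethylenedioxy)-3,5,7-trioxotetracosanoate, via trilithio trianion 12 (not isolated)
Conditions: 11 (1.3 equiv), LiN(iPr)2 (3.1 equiv per 11), THF, −78 → 0 °C; then 7, −78 → −20 °C; AcOH, −78 °C; crude 13 taken on without chromatography
Reagents that add atoms: none
Why: This is terminal acylation of a 1,3,5-tricarbonyl trianion, in which the last-formed and most basic C6 carbanion is the reactive site, the ester of 11 is shielded as its enolate, and the chelated Weinreb adduct holds until the acetic acid quench, so the new acidic C6 methylene cannot consume trianion.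

Step 6
Reactants: 13 methyl 9,9-(ethylenedioxy)-3,5,7-trioxotetracosanoate
Product: 15 methyl 2,4-dihydroxy-6-[(2-pentadecyl-1,3-dioxolan-2-yl)methyl]benzoate, via cyclic aldol 14 (not isolated)
Conditions: KOH (0.5 M aq, 5 equiv), THF, 0 °C → rt, Ar; AcOH to pH 6
Reagents that add atoms: none
Why: Hydroxide converts 13 into its polyenolate, whose C2 carbon (between the ester and the C3 carbonyl) adds to the C7 carbonyl to give the cyclic aldol 14, after which E1cB loss of the C7 hydroxyl and enolisation of the C3 and C5 carbonyls deliver the aromatic ring irreversibly. The closest known reaction type is the base-mediated aldol cyclisation of 3,5,7-triketo esters to orsellinate-type 2,4-dihydroxy-6-alkylbenzoates. The single ring (C2–C3–C4–C5–C6–C7) closes 6-exo-trig at the C7 carbonyl, a mode that is favoured whether the nucleophile is counted through its ester enolate form (enolexo) or through its C3 enolate form (enolendo). No stereocentre survives, because the two sp3 centres of 14 (C2 and C7) form without control and are erased on aromatisation. The step needs C2-to-C7 aldol closure to beat C6-to-C1 Claisen closure and lactonisation of the C5 enol oxygen onto C1: the ketone is a better electrophile than an ester conjugated with its own enolate, water supplies the proton transfers that make dehydration fast and irreversible, and the anhydrous NaOMe or Mg(OMe)2 conditions that favour the Claisen mode are avoided. The dioxolane at C9 leaves C8 as a singly activated methylene, so the competing C8-to-C3 aldol is not populated, and it keeps C9 from acting as an electrophile or from lactonising with the ortho ester afterwards.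

Step 7
Reactants: 15 methyl 2,4-dihydroxy-6-[(2-pentadecyl-1,3-dioxolan-2-yl)methyl]benzoate
Product: 17 5-[(2-pentadecyl-1,3-dioxolan-2-yl)methyl]benzene-1,3-diol, via resorcylic acid 16 (not isolated)
Conditions: KOH (10 equiv), MeOH–H2O, reflux, Ar; AcOH to pH 7
Reagents that add atoms: none
Why: Ester saponification is followed in the same hot alkaline medium by protodecarboxylation of the 2,4-dihydroxybenzoate (ipso-protonation of the electron-rich ring carbon, then loss of CO2), while the dioxolane is inert to base and no free carboxylic acid ever sits next to it, so lactonisation cannot start.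

Step 8
Reactants: 17 5-[(2-pentadecyl-1,3-dioxolan-2-yl)methyl]benzene-1,3-diol
Product: 18 1-(3,5-dihydroxyphenyl)heptadecan-2-one
Conditions: 1 M aq HCl, THF, rt
Reagents that add atoms: water, O
Why: This is acid-catalysed hydrolysis of the dioxolane through its oxocarbenium ion, and with the ortho carboxyl gone and both phenols meta to the side chain the freed ketone has no partner for cyclisation.

**Compound list**
1 | palmitoyl chloride (hexadecanoyl chloride) | CCCCCCCCCCCCCCCC(=O)Cl | starting material
2 | Meldrum's acid (2,2-dimethyl-1,3-dioxane-4,6-dione) | CC1(C)OC(=O)CC(=O)O1 | starting material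
3 | 5-(1-hydroxyhexadecylidene)-2,2-dimethyl-1,3-dioxane-4,6-dione | CCCCCCCCCCCCCCCC(O)=C1C(=O)OC(C)(C)OC1=O | intermediate
4 | palmitoylketene (3-oxooctadec-1-en-1-one), not isolated | CCCCCCCCCCCCCCCC(=O)C=C=O | intermediate
5 | N-methoxy-N-methyl-3-oxooctadecanamide | CCCCCCCCCCCCCCCC(=O)CC(=O)N(C)OC | intermediate
6 | ethylene glycol | OCCO | starting material
7 | N-methoxy-N-methyl-2-(2-pentadecyl-1,3-dioxolan-2-yl)acetamide | CCCCCCCCCCCCCCCC1(CC(=O)N(C)OC)OCCO1 | intermediate
8 | methyl acetoacetate | CC(=O)CC(=O)OC | starting material
9 | N-methoxy-N-methylacetamide | CC(=O)N(C)OC | starting material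
10 | dilithio dianion of methyl acetoacetate, not isolated | [Li+].[Li+].C=C([O-])C=C([O-])OC | intermediate
11 | methyl 3,5-dioxohexanoate | CC(=O)CC(=O)CC(=O)OC | intermediate
12 | trilithio trianion of methyl 3,5-dioxohexanoate, not isolated | [Li+].[Li+].[Li+].C=C([O-])C=C([O-])C=C([O-])OC | intermediate
13 | methyl 9,9-(ethylenedioxy)-3,5,7-trioxotetracosanoate | CCCCCCCCCCCCCCCC1(CC(=O)CC(=O)CC(=O)CC(=O)OC)OCCO1 | intermediate
14 | methyl 2-hydroxy-4,6-dioxo-2-[(2-pentadecyl-1,3-dioxolan-2-yl)methyl]cyclohexane-1-carboxylate (cyclic aldol, mixture of stereoisomers, not isolated) | CCCCCCCCCCCCCCCC1(CC2(O)CC(=O)CC(=O)C2C(=O)OC)OCCO1 | intermediate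
15 | methyl 2,4-dihydroxy-6-[(2-pentadecyl-1,3-dioxolan-2-yl)methyl]benzoate | CCCCCCCCCCCCCCCC1(Cc2cc(O)cc(O)c2C(=O)OC)OCCO1 | intermediate
16 | 2,4-dihydroxy-6-[(2-pentadecyl-1,3-dioxolan-2-yl)methyl]benzoic acid (present as its potassium salt, not isolated) | CCCCCCCCCCCCCCCC1(Cc2cc(O)cc(O)c2C(=O)O)OCCO1 | intermediate
17 | 5-[(2-pentadecyl-1,3-dioxolan-2-yl)methyl]benzene-1,3-diol | CCCCCCCCCCCCCCCC1(Cc2cc(O)cc(O)c2)OCCO1 | intermediate
18 | 1-(3,5-dihydroxyphenyl)heptadecan-2-one | CCCCCCCCCCCCCCCC(=O)Cc1cc(O)cc(O)c1 | target

Total step count: 8
Longest linear sequence: 7 steps (steps 1, 2, 3, 5, 6, 7 and 8, from palmitoyl chloride)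

**Steps most likely to fail**

Step 6. The ring may close in the wrong sense, by attack of the C6 enolate on the ester carbonyl or by acylation of the C5 enol oxygen. The dioxolane may also open by β-elimination through the C8 enolate before the ring has formed.

The fallback sets out from 7 and locks the carboxyl end in a dioxinone ring. There the chain stands trans to the lactone carbonyl across the ring double bond, so closure onto the carboxyl carbon is geometrically impossible.
- Commercial 2,2,6-trimethyl-4H-1,3-dioxin-4-one is deprotonated with LiN(SiMe3)2 (THF, −78 °C) and acetylated with acetyl chloride to 2,2-dimethyl-6-(2-oxopropyl)-4H-1,3-dioxin-4-one F1.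
- The dianion of this ketone (LiN(iPr)2, 2 equiv) is acylated with 7 to 2,2-dimethyl-6-[2,4-dioxo-5-(2-pentadecyl-1,3-dioxolan-2-yl)pentyl]-4H-1,3-dioxin-4-one F2.
- Et3N in CH2Cl2 at rt should bring about the same C2–C7 aldol aromatisation to 7-hydroxy-2,2-dimethyl-5-[(2-pentadecyl-1,3-dioxolan-2-yl)methyl]-4H-1,3-benzodioxin-4-one F3.
- Hot aqueous-methanolic KOH opens the acetonide lactone and decarboxylates through 16, so the sequence comes back to the route at 17.

Step 5. The trianion may abstract a proton from the α-methylene of the amide, and the dioxolane then opens by β-elimination. Incomplete third deprotonation of 11 would also lower conversion.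

The fallback sets out from 7 and replaces acylation by aldol addition and oxidation.
- iBu2AlH (THF, −78 °C) reduces 7 to 2-(2-pentadecyl-1,3-dioxolan-2-yl)acetaldehyde F4.
- Addition of trianion 12 to this aldehyde at −78 °C should be much faster than proton transfer. It gives methyl 9,9-(ethylenedioxy)-7-hydroxy-3,5-dioxotetracosanoate F5, which is racemic, and its carbinol centre is destroyed in the next operation.
- Dess–Martin periodinane with NaHCO3 in CH2Cl2 oxidises the alcohol, and the sequence comes back to the route at 13.

Step 7. Hydroxide may attack the doubly ortho-substituted, phenoxide-deactivated ester only slowly, decarboxylation may stop short of completion, and the resorcinolate may oxidise in hot alkali.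

The fallback sets out from 15 and makes deliberate use of lactonisation.
- pTsOH·H2O in aqueous dioxane at 80 °C removes the dioxolane, and the enol of the freed ketone closes onto the neighbouring ester to give 6,8-dihydroxy-3-pentadecyl-1H-isochromen-1-one F6.
- This enol lactone is a far better acyl donor than the methyl ester. Aqueous KOH should open it at rt to the salt of 2,4-dihydroxy-6-(2-oxoheptadecyl)benzoic acid F7.
- F7 is kept alkaline so that it cannot re-lactonise, and it loses CO2 on heating. The sequence comes back to the route at 18.

**Further compounds**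
F1 | step 6 | 2,2-dimethyl-6-(2-oxopropyl)-4H-1,3-dioxin-4-one | CC(=O)CC1=CC(=O)OC(C)(C)O1
F2 | step 6 | 2,2-dimethyl-6-[2,4-dioxo-5-(2-pentadecyl-1,3-dioxolan-2-yl)pentyl]-4H-1,3-dioxin-4-one | CCCCCCCCCCCCCCCC1(CC(=O)CC(=O)CC2=CC(=O)OC(C)(C)O2)OCCO1
F3 | step 6 | 7-hydroxy-2,2-dimethyl-5-[(2-pentadecyl-1,3-dioxolan-2-yl)methyl]-4H-1,3-benzodioxin-4-one | CCCCCCCCCCCCCCCC1(Cc2cc(O)cc3OC(C)(C)OC(=O)c23)OCCO1
F4 | step 5 | 2-(2-pentadecyl-1,3-dioxolan-2-yl)acetaldehyde | CCCCCCCCCCCCCCCC1(CC=O)OCCO1
F5 | step 5 | methyl 9,9-(ethylenedioxy)-7-hydroxy-3,5-dioxotetracosanoate (racemic) | CCCCCCCCCCCCCCCC1(CC(O)CC(=O)CC(=O)CC(=O)OC)OCCO1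
F6 | step 7 | 6,8-dihydroxy-3-pentadecyl-1H-isochromen-1-one | CCCCCCCCCCCCCCCC1=Cc2cc(O)cc(O)c2C(=O)O1
F7 | step 7 | 2,4-dihydroxy-6-(2-oxoheptadecyl)benzoic acid | CCCCCCCCCCCCCCCC(=O)Cc1cc(O)cc(O)c1C(=O)O
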